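The route rests on disconnecting C2–C3 of the tetradecan-3-one chain, the bond between the ketone carbon and the methylene of the two-carbon tether to the guaiacyl ring. The feature exploited is that C1–C2 is an ethylene bridge between the benzene ring and the C3 carbonyl, i.e. a hydroacylated vinylarene whose benzylic C1 stabilises a radical. In one operation, a photoredox, phosphine-mediated deoxygenative hydroacylation turns (S)-3-acetoxydodecanoic acid into its acyl radical and adds it anti-Markovnikov to the vinyl group of commercial 4-benzyloxy-3-methoxystyrene. The C5 stereocentre comes from a Noyori hydrogenation, and hydrogenolysis of the benzyl ether ends the route.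

Key step: step 4

Remark: methyl 3-oxododecanoate and 4-benzyloxy-3-methoxystyrene are taken as catalogue compounds; chain atoms are numbered as in 1-aryltetradecan-3-one (C1 benzylic, C3 ketone, C5 acetoxy carbon, which is S in the target).

Step 1
Reactants: 1 methyl 3-oxododecanoate
Product: 2 methyl (3S)-3-hydroxydodecanoate
Conditions: [RuCl(p-cymene)((S)-BINAP)]Cl (0.2 mol%), H2 (30 bar), MeOH, 50 °C
Reagents that add atoms: none
Why: Noyori asymmetric hydrogenation of a β-keto ester, in which the substrate chelates ruthenium through both carbonyl oxygens and the (S)-BINAP ligand directs hydride to the ketone face that gives the (S)-carbinol, the established sense for simple 3-oxoalkanoates.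

Step 2
Reactants: 2 methyl (3S)-3-hydroxydodecanoate
Product: 3 (3S)-3-hydroxydodecanoic acid
Conditions: LiOH·H2O (2 equiv), THF/H2O 3:1, 0 °C to rt; then 1 M HCl to pH 2
Reagents that add atoms: lithium hydroxide, [Li+].[OH-]
Why: Saponification (BAc2 ester hydrolysis) under mild conditions should leave the carbinol centre, which bears no acidic hydrogen, untouched and avoid dehydration of the β-hydroxy ester.

Step 3
Reactants: 3 (3S)-3-hydroxydodecanoic acid
Product: 4 (3S)-3-acetoxydodecanoic acid
Conditions: Ac2O (3 equiv), pyridine, 0 °C to rt; then H2O, rt; 1 M HCl work-up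
Reagents that add atoms: acetic anhydride, CC(=O)OC(C)=O
Why: Pyridine-mediated O-acetylation of the secondary alcohol does not break the C–O bond at the stereocentre, so the (S) configuration is retained, and the aqueous quench returns any mixed anhydride to the free acid.

Step 4
Reactants: 4 (3S)-3-acetoxydodecanoic acid; 5 4-benzyloxy-3-methoxystyrene (2 equiv)
Product: 6 (5S)-1-[4-(benzyloxy)-3-methoxyphenyl]-3-oxotetradecan-5-yl acetate
Conditions: Ir[dF(Me)ppy]2(dtbbpy)PF6 (2 mol%), PMe2Ph (1.5 equiv), 2,6-lutidine (1 equiv), degassed MeCN, blue LEDs (450 nm), rt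
Reagents that add atoms: none
Why: The excited Ir(III) photocatalyst oxidises the phosphine to its radical cation, the carboxylate of 4 adds at phosphorus, and β-scission of the resulting phosphoranyl radical (driven by P=O formation) releases the C3 acyl radical, which adds to the unsubstituted terminus of the vinyl group of 5 and so forms the C2–C3 bond; the benzylic C1 radical is then reduced by Ir(II) and protonated by lutidinium, closing a redox-neutral cycle. The closest known reaction type is the phosphine-mediated photoredox deoxygenative anti-Markovnikov hydroacylation of styrenes with aliphatic carboxylic acids, a Giese-type acyl radical addition. No ring is closed and no stereocentre is formed; the C5 acetoxy centre sits β to the acyl radical, carries no acidic hydrogen and should pass through unchanged. The step needs anti-Markovnikov regioselectivity, which is secured by formation of the aryl-stabilised benzylic radical, and oxidation of the phosphine in preference to the electron-rich arene, which is secured by a photocatalyst with only a moderately oxidising excited state. Addition to the styrene, used in excess, should outrun decarbonylation of the primary-alkyl acyl radical, and the weak base 2,6-lutidine should leave the base-sensitive β-acetoxy ketone intact.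

Step 5
Reactants: 6 (5S)-1-[4-(benzyloxy)-3-methoxyphenyl]-3-oxotetradecan-5-yl acetate
Product: 7 (5S)-1-(4-hydroxy-3-methoxyphenyl)-3-oxotetradecan-5-yl acetate (target)
Conditions: H2 (1 atm), 10% Pd/C, EtOAc, rt
Reagents that add atoms: none
Why: Catalytic hydrogenolysis of the aryl benzyl ether runs under neutral conditions in which the aliphatic ketone, the acetate and the non-benzylic stereocentre are inert, so the β-acetoxy ketone never meets base.

Compound list
1 | methyl 3-oxododecanoate | CCCCCCCCCC(=O)CC(=O)OC | starting material
2 | methyl (3S)-3-hydroxydodecanoate | CCCCCCCCC[C@H](O)CC(=O)OC | intermediate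
3 | (3S)-3-hydroxydodecanoic acid | CCCCCCCCC[C@H](O)CC(=O)O | intermediate
4 | (3S)-3-acetoxydodecanoic acid | CCCCCCCCC[C@@H](CC(=O)O)OC(C)=O | intermediate
5 | 4-benzyloxy-3-methoxystyrene (1-benzyloxy-2-methoxy-4-vinylbenzene) | C=Cc1ccc(OCc2ccccc2)c(OC)c1 | starting material
6 | (5S)-1-[4-(benzyloxy)-3-methoxyphenyl]-3-oxotetradecan-5-yl acetate | CCCCCCCCC[C@@H](CC(=O)CCc1ccc(OCc2ccccc2)c(OC)c1)OC(C)=O | intermediate
7 | (5S)-1-(4-hydroxy-3-methoxyphenyl)-3-oxotetradecan-5-yl acetate | CCCCCCCCC[C@@H](CC(=O)CCc1ccc(O)c(OC)c1)OC(C)=O | target

Total step count: 5. Longest linear sequence: 5 steps (1 → 2 → 3 → 4 → 6 → 7).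

Steps most likely to fail

Step 4 (key step). The acyl radical may form too slowly or be lost by decarbonylation or hydrogen abstraction. The electron-rich benzylic radical may be reduced too slowly and enter oligomerisation of the styrene. Acetic acid may also be eliminated from the β-acetoxy ketone under the amine base. The fallback sets out from 5 and 4 and comes back at 6, forming the same C2–C3 bond by polar cross-coupling. Hydroboration of 5 with 9-BBN (THF, 0 °C to rt) should give the B-(2-arylethyl)-9-borabicyclo[3.3.1]nonane F1, which is oxidised in the same flask (NaOH, H2O2) to 2-[4-(benzyloxy)-3-methoxyphenyl]ethanol F2. Iodination (I2, PPh3, imidazole, CH2Cl2) should give 1-benzyloxy-4-(2-iodoethyl)-2-methoxybenzene F3, and zinc insertion (Zn dust, LiCl, THF) the alkylzinc iodide 2-[4-(benzyloxy)-3-methoxyphenyl]ethylzinc iodide F4. Acid 4 is converted with oxalyl chloride (cat. DMF, CH2Cl2, 0 °C) into (3S)-3-acetoxydodecanoyl chloride F5. Negishi acylation of F5 with F4 (Pd(PPh3)4, THF, 0 °C to rt) should give 6 without any base.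

Step 3. Activation of the hydroxy acid by the anhydride may lead to β-elimination to the 2-enoic acid or to intermolecular O-acylation through the mixed anhydride (oligoester formation). The fallback sets out from 3 and comes back at 4, masking the acid during acetylation. Alkylation of 3 (BnBr, KHCO3, DMF, rt) should give benzyl (3S)-3-hydroxydodecanoate F6. Acetylation (Ac2O, pyridine, cat. DMAP, 0 °C) should give benzyl (3S)-3-acetoxydodecanoate F7. Hydrogenolysis (H2, Pd/C, EtOAc) should then release 4.

Step 5. Elimination of acetic acid on the catalyst surface, followed by hydrogenation of the resulting enone, would remove the acetoxy group, and debenzylation may stall. The fallback sets out from 4 and comes back at 7, replacing the benzyl ether by a silyl ether that is removed by fluoride under slightly acidic conditions. Commercial 2-methoxy-4-vinylphenol is silylated (TBSCl, imidazole, DMF) to tert-butyl(2-methoxy-4-vinylphenoxy)dimethylsilane F8. The hydroacylation of step 4 with 4 in place of 5 should give (5S)-1-[4-(tert-butyldimethylsilyloxy)-3-methoxyphenyl]-3-oxotetradecan-5-yl acetate F9. Desilylation (HF·pyridine, THF, 0 °C) should give 7.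

Further compounds
F1 | step 4 | 9-{2-[4-(benzyloxy)-3-methoxyphenyl]ethyl}-9-borabicyclo[3.3.1]nonane | COc1cc(CCB2C3CCCC2CCC3)ccc1OCc1ccccc1
F2 | step 4 | 2-[4-(benzyloxy)-3-methoxyphenyl]ethanol | COc1cc(CCO)ccc1OCc1ccccc1
F3 | step 4 | 1-benzyloxy-4-(2-iodoethyl)-2-methoxybenzene | COc1cc(CCI)ccc1OCc1ccccc1
F4 | step 4 | 2-[4-(benzyloxy)-3-methoxyphenyl]ethylzinc iodide | COc1cc(CC[Zn]I)ccc1OCc1ccccc1
F5 | step 4 | (3S)-3-acetoxydodecanoyl chloride | CCCCCCCCC[C@@H](CC(=O)Cl)OC(C)=O
F6 | step 3 | benzyl (3S)-3-hydroxydodecanoate | CCCCCCCCC[C@H](O)CC(=O)OCc1ccccc1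
F7 | step 3 | benzyl (3S)-3-acetoxydodecanoate | CCCCCCCCC[C@@H](CC(=O)OCc1ccccc1)OC(C)=O
F8 | step 5 | tert-butyl(2-methoxy-4-vinylphenoxy)dimethylsilane | C=Cc1ccc(O[Si](C)(C)C(C)(C)C)c(OC)c1
F9 | step 5 | (5S)-1-[4-(tert-butyldimethylsilyloxy)-3-methoxyphenyl]-3-oxotetradecan-5-yl acetate | CCCCCCCCC[C@@H](CC(=O)CCc1ccc(O[Si](C)(C)C(C)(C)C)c(OC)c1)OC(C)=O
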